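Ring A is a masked hydroquinone. O1 on C8a and the hydroxyl on C6 stand para, C7 bears OMe beside C6, and C4a bears the C4 carbonyl beside C8a. That is the 4-alkoxyphenol pattern of a Dötz benzannulation, so ring A is cut at C5–C6, C4a–C8a and C8–C8a. In one operation the zerovalent chromium benzyloxy(1-methoxyvinyl)carbene 7, the terminal alkyne 14 (a silyl-protected propargylic alcohol that already holds C4, C3 and ring B) and one CO ligand give phenol 16. The C6 and C7 oxygens are told apart as benzyl and methyl ethers. Desilylation, oxidation, one-carbon closure of ring C and hydrogenolysis then finish the isoflavone.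

Key step: step 7

Remark: the target has no stereocentre. The carbinol carbon that becomes C4 is carried as a racemate from step 5 and is flattened in step 9. In the SMILES the CO ligands are drawn as Cr=C=O and the η6 bond of 15 as a dot.

Step 1
Reactants: 1 methyl vinyl ether; 2 chromium hexacarbonyl Cr(CO)6
Product: 5 tetramethylammonium pentacarbonyl[(1-methoxyethenyl)(oxido)carbene]chromate, via 1-methoxyvinyllithium 3 (not isolated), via lithium acylchromate 4 (not isolated)
Conditions: t-BuLi, THF, −78 → 0 °C; Cr(CO)6, THF–Et2O, 0 °C → rt; Me4NBr, degassed H2O, CH2Cl2 extraction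
Reagents that add atoms: tetramethylammonium bromide, C[N+](C)(C)C.[Br-]; tert-butyllithium, [Li]C(C)(C)C (its lithium stays only in 3 and 4)
Why: α-Metalation of the enol ether by t-BuLi is standard, the vinyllithium adds to a CO ligand as in the Fischer carbene synthesis, and cation exchange should give an acylchromate salt that dissolves in CH2Cl2 and can be stored cold.

Step 2
Reactants: 5 tetramethylammonium pentacarbonyl[(1-methoxyethenyl)(oxido)carbene]chromate
Product: 7 pentacarbonyl[(benzyloxy)(1-methoxyethenyl)carbene]chromium, via acetoxycarbene complex 6 (not isolated)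
Conditions: AcBr, CH2Cl2, −40 °C; BnOH, −40 → 0 °C
Reagents that add atoms: benzyl alcohol, OCc1ccccc1; acetyl bromide, CC(=O)Br (its acetyl group stays only in 6)
Why: O-Acylation of the acylchromate gives a strongly electrophilic acyloxycarbene that takes up the alcohol at the carbene carbon by addition–elimination (acyloxycarbene alcoholysis), while the α-methoxy group lowers the acceptor character of the CH2 terminus so that conjugate addition of the alcohol should stay behind.

Step 3
Reactants: 8 3,4,5-trimethoxyphenylacetic acid
Product: 10 N-methoxy-N-methyl-2-(3,4,5-trimethoxyphenyl)acetamide, via acylimidazole 9 (not isolated)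
Conditions: CDI, CH2Cl2, rt; MeNHOMe·HCl, rt
Reagents that add atoms: N,O-dimethylhydroxylamine hydrochloride, CNOC.Cl; 1,1'-carbonyldiimidazole, O=C(n1ccnc1)n1ccnc1 (its imidazolyl group stays only in 9)
Why: Weinreb amide formation through the acylimidazole is a mild amide coupling that leaves the aryl methyl ethers untouched.

Step 4
Reactants: 10 N-methoxy-N-methyl-2-(3,4,5-trimethoxyphenyl)acetamide
Product: 11 2-(3,4,5-trimethoxyphenyl)acetaldehyde
Conditions: i-Bu2AlH, THF, −78 °C; aq. potassium sodium tartrate; used without delay
Reagents that add atoms: none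
Why: In this Weinreb amide reduction the chelated tetrahedral aluminium adduct lasts until work-up, so hydride delivery stops at the aldehyde, and the route never passes through a terminal ynone that the released hydroxylamine could attack in a Michael sense.

Step 5
Reactants: 11 2-(3,4,5-trimethoxyphenyl)acetaldehyde; 12 ethynylmagnesium bromide
Product: 13 rac-1-(3,4,5-trimethoxyphenyl)but-3-yn-2-ol
Conditions: THF, −20 → 0 °C; sat. aq. NH4Cl
Reagents that add atoms: none
Why: Grignard 1,2-addition of the weakly basic alkynyl reagent should outrun enolisation of the arylacetaldehyde; the new carbinol centre (future C4) forms without control as a racemate, which is harmless because step 9 removes it.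

Step 6
Reactants: 13 rac-1-(3,4,5-trimethoxyphenyl)but-3-yn-2-ol
Product: 14 rac-tert-butyldimethyl{[1-(3,4,5-trimethoxyphenyl)but-3-yn-2-yl]oxy}silane
Conditions: TBSCl, imidazole, DMF, rt
Reagents that add atoms: tert-butyldimethylsilyl chloride, CC(C)(C)[Si](C)(C)Cl
Why: Imidazole-promoted silylation of a secondary alcohol is routine, and the bulky silyl ether both keeps the oxygen out of the ketene chemistry of step 7 and sharpens the size difference between the two alkyne ends.

Step 7
Reactants: 7 pentacarbonyl[(benzyloxy)(1-methoxyethenyl)carbene]chromium; 14 rac-tert-butyldimethyl{[1-(3,4,5-trimethoxyphenyl)but-3-yn-2-yl]oxy}silane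
Product: 16 rac-4-(benzyloxy)-2-[1-(tert-butyldimethylsilyloxy)-2-(3,4,5-trimethoxyphenyl)ethyl]-5-methoxyphenol, via arene tricarbonylchromium complex 15 (not isolated)
Conditions: 7 (1.2 equiv), THF (0.1 M), 55 °C, Ar, dark; then air, MeCN–Et2O, rt; Et3N-deactivated silica
Reagents that add atoms: none
Why: Loss of one cis CO ligand lets 14 bind and insert into the Cr=C bond (C5–C6), and migration of CO to the new carbene carbon (C4a–C8a) gives a chromium-bound dienylketene. Ring A closes by a 6π-electrocyclisation of this dienylketene between the ketene carbon and the CH2 terminus (C8–C8a), and enolisation gives the phenol as its Cr(CO)3 complex 15, from which air in a donor solvent frees 16. The closest known reaction is the Dötz benzannulation of alkenyl(alkoxy)carbene complexes of zerovalent chromium with terminal alkynes, a class that includes α-alkoxyalkenyl complexes made from lithiated cyclic enol ethers and propargylic silyl ethers as the alkyne partner. No stereocentre is formed, since the carbinol carbon is carried unchanged as a racemate and the planar chirality of 15 disappears on demetalation. The regioselectivity needed, the substituted alkyne carbon next to the CO-derived C8a, is secured by the steric contrast between H and the branched CH(OTBS)CH2Ar group in the vinylcarbene intermediate. The chemoselectivity needed, a phenol rather than five-membered ring, furan or cyclobutenone products and no quinone, is served by the alkenyl (not aryl) carbene, by the silyl cap that keeps the oxygen from trapping the ketene, and by demetalation with air instead of a strong oxidant.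

Step 8
Reactants: 16 rac-4-(benzyloxy)-2-[1-(tert-butyldimethylsilyloxy)-2-(3,4,5-trimethoxyphenyl)ethyl]-5-methoxyphenol
Product: 17 rac-4-(benzyloxy)-2-[1-hydroxy-2-(3,4,5-trimethoxyphenyl)ethyl]-5-methoxyphenol
Conditions: Bu4NF, AcOH (1:1), THF, rt
Reagents that add atoms: none
Why: Fluoride-driven Si–O cleavage is reliable, and the acetic acid buffer keeps the phenol protonated so that neither silyl migration nor o-quinone methide formation at the activated benzylic carbon is set off.

Step 9
Reactants: 17 rac-4-(benzyloxy)-2-[1-hydroxy-2-(3,4,5-trimethoxyphenyl)ethyl]-5-methoxyphenol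
Product: 18 1-[5-(benzyloxy)-2-hydroxy-4-methoxyphenyl]-2-(3,4,5-trimethoxyphenyl)ethan-1-one
Conditions: DDQ (1.05 equiv), anhydrous 1,4-dioxane, rt
Reagents that add atoms: none
Why: DDQ dehydrogenation of benzylic alcohols activated by ortho or para hydroxy and alkoxy groups is a known selective oxidation that tolerates electron-rich free phenols: hydride loss from the carbinol C–H, helped by the ortho OH and para OMe, gives the protonated ketone directly, no water is present to divert the hydroquinone monoether to a quinone, and the hydrogen-bonded ketone is deactivated against further oxidation.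

Step 10
Reactants: 18 1-[5-(benzyloxy)-2-hydroxy-4-methoxyphenyl]-2-(3,4,5-trimethoxyphenyl)ethan-1-one
Product: 20 6-(benzyloxy)-7-methoxy-3-(3,4,5-trimethoxyphenyl)-4H-chromen-4-one, via enaminone 19 (not isolated)
Conditions: Me2NCH(OMe)2 (3 equiv), PhMe, 100 °C
Reagents that add atoms: N,N-dimethylformamide dimethyl acetal, CN(C)C(OC)OC
Why: Condensation of the acidic deoxybenzoin CH2 with the formamide acetal gives the enaminone, whose β-carbon (C2) is attacked by the ortho phenol in a 6-endo addition–elimination that expels dimethylamine, which is the standard enaminone route to isoflavones.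

Step 11
Reactants: 20 6-(benzyloxy)-7-methoxy-3-(3,4,5-trimethoxyphenyl)-4H-chromen-4-one
Product: 21 6-hydroxy-7-methoxy-3-(3,4,5-trimethoxyphenyl)-4H-chromen-4-one
Conditions: H2 (1 atm), Pd/C, EtOAc–THF, rt, stopped after one equivalent of H2
Reagents that add atoms: none
Why: Catalytic hydrogenolysis of an aryl benzyl ether over Pd/C is much faster than saturation of the trisubstituted, vinylogous-ester C2=C3 bond of an isoflavone, so monitored uptake should free the C6 hydroxyl alone.

Compound list
1 | methyl vinyl ether | C=COC | starting material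
2 | chromium hexacarbonyl Cr(CO)6 | O=C=[Cr](=C=O)(=C=O)(=C=O)(=C=O)=C=O | starting material
3 | 1-methoxyvinyllithium | [Li]C(=C)OC | intermediate
4 | lithium pentacarbonyl[(1-methoxyethenyl)(oxido)carbene]chromate | C=C(OC)C([O-])=[Cr](=C=O)(=C=O)(=C=O)(=C=O)=C=O.[Li+] | intermediate
5 | tetramethylammonium pentacarbonyl[(1-methoxyethenyl)(oxido)carbene]chromate | C=C(OC)C([O-])=[Cr](=C=O)(=C=O)(=C=O)(=C=O)=C=O.C[N+](C)(C)C | intermediate
6 | pentacarbonyl[(acetyloxy)(1-methoxyethenyl)carbene]chromium | C=C(OC)C(OC(C)=O)=[Cr](=C=O)(=C=O)(=C=O)(=C=O)=C=O | intermediate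
7 | pentacarbonyl[(benzyloxy)(1-methoxyethenyl)carbene]chromium | C=C(OC)C(OCc1ccccc1)=[Cr](=C=O)(=C=O)(=C=O)(=C=O)=C=O | intermediate
8 | 3,4,5-trimethoxyphenylacetic acid | COc1cc(CC(=O)O)cc(OC)c1OC | starting material
9 | 1-(1H-imidazol-1-yl)-2-(3,4,5-trimethoxyphenyl)ethan-1-one | COc1cc(CC(=O)n2ccnc2)cc(OC)c1OC | intermediate
10 | N-methoxy-N-methyl-2-(3,4,5-trimethoxyphenyl)acetamide | COc1cc(CC(=O)N(C)OC)cc(OC)c1OC | intermediate
11 | 2-(3,4,5-trimethoxyphenyl)acetaldehyde | COc1cc(CC=O)cc(OC)c1OC | intermediate
12 | ethynylmagnesium bromide | C#C[Mg]Br | starting material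
13 | rac-1-(3,4,5-trimethoxyphenyl)but-3-yn-2-ol | C#CC(O)Cc1cc(OC)c(OC)c(OC)c1 | intermediate
14 | rac-tert-butyldimethyl{[1-(3,4,5-trimethoxyphenyl)but-3-yn-2-yl]oxy}silane | C#CC(Cc1cc(OC)c(OC)c(OC)c1)O[Si](C)(C)C(C)(C)C | intermediate
15 | tricarbonyl(η6-arene)chromium complex of phenol 16, Cr(CO)3 on ring A, mixture of diastereomers | COc1cc(O)c(cc1OCc1ccccc1)C(Cc1cc(OC)c(OC)c(OC)c1)O[Si](C)(C)C(C)(C)C.O=C=[Cr](=C=O)=C=O | intermediate
16 | rac-4-(benzyloxy)-2-[1-(tert-butyldimethylsilyloxy)-2-(3,4,5-trimethoxyphenyl)ethyl]-5-methoxyphenol | COc1cc(O)c(cc1OCc1ccccc1)C(Cc1cc(OC)c(OC)c(OC)c1)O[Si](C)(C)C(C)(C)C | intermediate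
17 | rac-4-(benzyloxy)-2-[1-hydroxy-2-(3,4,5-trimethoxyphenyl)ethyl]-5-methoxyphenol | COc1cc(O)c(cc1OCc1ccccc1)C(O)Cc1cc(OC)c(OC)c(OC)c1 | intermediate
18 | 1-[5-(benzyloxy)-2-hydroxy-4-methoxyphenyl]-2-(3,4,5-trimethoxyphenyl)ethan-1-one | COc1cc(O)c(cc1OCc1ccccc1)C(=O)Cc1cc(OC)c(OC)c(OC)c1 | intermediate
19 | 1-[5-(benzyloxy)-2-hydroxy-4-methoxyphenyl]-3-(dimethylamino)-2-(3,4,5-trimethoxyphenyl)prop-2-en-1-one (push–pull C=C, geometry labile and not specified) | COc1cc(O)c(cc1OCc1ccccc1)C(=O)C(=CN(C)C)c1cc(OC)c(OC)c(OC)c1 | intermediate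
20 | 6-(benzyloxy)-7-methoxy-3-(3,4,5-trimethoxyphenyl)-4H-chromen-4-one | COc1cc2occ(-c3cc(OC)c(OC)c(OC)c3)c(=O)c2cc1OCc1ccccc1 | intermediate
21 | 6-hydroxy-7-methoxy-3-(3,4,5-trimethoxyphenyl)-4H-chromen-4-one (CNP0248931.0) | COc1cc2occ(-c3cc(OC)c(OC)c(OC)c3)c(=O)c2cc1O | target

Total step count: 11.
Longest linear sequence: 9 steps (steps 3 to 11, from acid 8). The carbene branch (steps 1 and 2) joins at step 7.

Steps most likely to fail

**Step 7.**
- Risks: thermal decay of the electron-rich carbene complex before the alkyne is taken up, repeated alkyne insertion leading to oligomers, or overoxidation of the hydroquinone monoether while chromium is removed.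
- Fallback: ring A is bought instead of built.
- It sets out from acid 8. Friedel–Crafts acylation of commercial 2-methoxyhydroquinone in neat BF3·OEt2 at about 80 °C is directed ortho to one hydroxyl and para to the methoxy group. It should give 1-(2,5-dihydroxy-4-methoxyphenyl)-2-(3,4,5-trimethoxyphenyl)ethan-1-one F1.
- Treatment of that ketone with DMF, MsCl and BF3·OEt2 (Vilsmeier-type formylation of the CH2 group followed by cyclisation) closes ring C. The fallback comes back to the route at target 21.

**Step 2.**
- Risks: collapse of the acetoxycarbene stage on warming, conjugate addition of the alcohol to the CH2 terminus, or acid-induced hydrolysis of the enol ether.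
- Fallback: the oxygen–benzyl bond is made by SN2 alkylation at the acylate oxygen instead of substitution at the carbene carbon.
- It sets out from salt 5. Benzyl bromide under phase-transfer conditions (Bu4NBr, CH2Cl2–H2O, rt) is a known O-alkylation of acylmetalates with reactive halides. It leads back to the route at 7.
- No compound outside the list is made (F0).

**Step 9.**
- Risks: competing oxidation of the hydroquinone monoether towards a quinone, acid-induced dehydration of the activated benzylic alcohol by the hydroquinone formed from DDQ, or hydride loss at the CH2 next to ring B.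
- Fallback: the phenol is capped before any oxidant is used. It sets out from 16.
- MOMCl and i-Pr2NEt in CH2Cl2 should give rac-{1-[5-(benzyloxy)-4-methoxy-2-(methoxymethoxy)phenyl]-2-(3,4,5-trimethoxyphenyl)ethoxy}(tert-butyl)dimethylsilane F2.
- Bu4NF in THF then gives rac-1-[5-(benzyloxy)-4-methoxy-2-(methoxymethoxy)phenyl]-2-(3,4,5-trimethoxyphenyl)ethan-1-ol F3.
- Dess–Martin periodinane with NaHCO3 in CH2Cl2 gives 1-[5-(benzyloxy)-4-methoxy-2-(methoxymethoxy)phenyl]-2-(3,4,5-trimethoxyphenyl)ethan-1-one F4.
- HCl in MeOH at 40 °C removes the acetal ortho to the carbonyl. The fallback comes back to the route at 18.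

Further compounds
F1 | step 7 | 1-(2,5-dihydroxy-4-methoxyphenyl)-2-(3,4,5-trimethoxyphenyl)ethan-1-one | COc1cc(O)c(cc1O)C(=O)Cc1cc(OC)c(OC)c(OC)c1
F0 | step 2 | none | none
F2 | step 9 | rac-{1-[5-(benzyloxy)-4-methoxy-2-(methoxymethoxy)phenyl]-2-(3,4,5-trimethoxyphenyl)ethoxy}(tert-butyl)dimethylsilane | COCOc1cc(OC)c(OCc2ccccc2)cc1C(Cc1cc(OC)c(OC)c(OC)c1)O[Si](C)(C)C(C)(C)C
F3 | step 9 | rac-1-[5-(benzyloxy)-4-methoxy-2-(methoxymethoxy)phenyl]-2-(3,4,5-trimethoxyphenyl)ethan-1-ol | COCOc1cc(OC)c(OCc2ccccc2)cc1C(O)Cc1cc(OC)c(OC)c(OC)c1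
F4 | step 9 | 1-[5-(benzyloxy)-4-methoxy-2-(methoxymethoxy)phenyl]-2-(3,4,5-trimethoxyphenyl)ethan-1-one | COCOc1cc(OC)c(OCc2ccccc2)cc1C(=O)Cc1cc(OC)c(OC)c(OC)c1
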